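The delta run is the easy place to start: by 1.5 h it had turned 32.1 % of its starting material, and by 7.6 h it had turned 40.8 %, after which the readings barely rose.

| flask | starting material | partner | free catalyst | product | time |
|---|---|---|---|---|---|
| delta | 1.00 M | 3.00 M | 0.00500 M |  |  |
| alpha | 0.600 M | 2.60 M | 0.00500 M |  |  |
| zeta | 1.00 M | 3.00 M | 0.00500 M | 0.500 M |  |
| epsilon | 1.00 M | 3.00 M | 0.00500 M |  | 95 h |

- delta run (time / h: [product] / M): 1.5: 0.321; 3.4: 0.371; 7.6: 0.408; 17: 0.416; 38: 0.433
- alpha run (time / h: [product] / M): 1.5: 0.224; 3.4: 0.244; 7.6: 0.248; 17: 0.259; 38: 0.280
- zeta run (time / h: [product] / M): 1.5: 0.819; 3.4: 0.895; 7.6: 0.914; 17: 0.909; 38: 0.920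

(standard deviation of a reading: 0.01 M)

- Overall: starting material + partner -> product, with free catalyst as catalyst.
- Constant volume, constant temperature.
- A reading of a species includes what of it is bound.
- "The second partner" is partner.

- product in the epsilon run at 95 h, as a share of the starting material charged

The epsilon flask is charged like the delta run, so I read its future from the delta tail. The gain per hour fell from 0.0263 h⁻¹ between 1.5 h and 3.4 h to 8.22 × 10⁻⁴ h⁻¹ between 7.6 h and 38 h. So I did not trust a straight line in hours, and I counted doublings of time instead. The creep per doubling, the share of the charge gained each time the elapsed time doubles, was 1.08 % in the delta run, a reading that carries the scatter of its two ends. From 38 h to 95 h lie 1.32 doublings, so my count gave 44.7 %.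

The forecast, made from the same runs, said 46 %, within 43.5 % to 49.5 %, holding that “The catalyst is dying, or being sequestered”. It stood 1.3 percentage points above my count.

The epsilon flask gave 44.8 %, inside the forecast's range.

    free catalyst + starting material → catalyst-substrate complex (207.7 M⁻¹ h⁻¹)
    catalyst-substrate complex + partner → product + free catalyst (145.8 M⁻¹ h⁻¹)
    2 partner → lost reagent (0.1026 M⁻¹ h⁻¹)
    free catalyst + partner → spent catalyst + partner (0.9936 M⁻¹ h⁻¹)

In these steps the partner of the epsilon flask, at its charge of 3.00 M, has a first half-life of 1.62 h by its own loss step alone. Taken to the alpha run, whose charge of starting material is smaller than that of the delta run, the delta creep in molar terms gives 4.17 % of the alpha charge between 7.6 h and 38 h, and the alpha readings there show 5.33 %.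

The earlier runs and the new flask come from a simulation with constants of no real substance, and the scatter is random.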